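**Plan**

- Dihydropyran numbering: O1, C2 (CH3), C3 (CHO), C4 (CH2CO2R), C5 (CO2Me), C6. The target is (2S,3S,4S): 2,3-cis and 3,4-trans.
- Cuts, in retrosynthetic order: the arm ester C–O (hydroxytyrosol off); O1–C2 (retro-oxa-Michael), with the C2 oxygen re-attached to the arm carboxyl as a δ-lactone; C4–C5 and C3–CHO together (retro-de Mayo); the lactone C3=C4 (metathesis) and its ester C–O.
- Enabling feature: the C3 formyl carbon and the C5(CO2Me)=C6H–O1 unit are the two halves of one methyl diformylacetate laid across a C3=C4 double bond, and C2–O plus the C4 acetic arm are the two ends of a six-membered β,γ-unsaturated lactone.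
- Forward: lactone ring by ring-closing metathesis; a cyclobutane is formed and cleaved in the photochemical step (no ring remains); the lactone is opened by E1cB and the dihydropyran closed by oxa-Michael addition; the side-chain ester is joined last, then debenzylation.
- Stereochemistry: (R)-but-3-en-2-ol gives the lactone methyl centre, which sends the photoaddition to the opposite face and so sets C4. That centre is then erased, and C2 and C3 are set from C4 under thermodynamic control in the ring closure.

Key step: step 4

Remark on the chemistry: 9 is written as the open hydroxymethylene aldehyde; it is expected to equilibrate with the cyclic hemiacetal formed between its enol oxygen and the C3 formyl group, and the later steps draw on the open form.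

**Route**

Step 1
Reactants: 1 (R)-but-3-en-2-ol; 2 but-3-enoic acid
Product: 3 (2R)-but-3-en-2-yl but-3-enoate
Conditions: DCC, DMAP (5 mol %), CH2Cl2, 0 °C
Reagents that add atoms: none
Why: Steglich esterification acylates the hydroxyl without breaking the C–O bond of the stereocentre (retention), and low temperature with little DMAP should keep the but-3-enoyl group from isomerising to the crotonate.

Step 2
Reactants: 3 (2R)-but-3-en-2-yl but-3-enoate
Product: 4 (6R)-6-methyl-3,6-dihydro-2H-pyran-2-one
Conditions: second-generation Grubbs catalyst (H2IMes)(PCy3)Cl2Ru=CHPh (3 mol %), 1,4-benzoquinone (10 mol %), CH2Cl2 (0.01 M), 40 °C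
Reagents that add atoms: none
Why: Ring-closing metathesis of two terminal alkenes to a six-membered ring is driven by loss of ethene, necessarily gives the cis ring alkene, leaves the allylic stereocentre untouched, and benzoquinone suppresses ruthenium hydride isomerisation of the double bond into conjugation.

Step 3
Reactants: 5 methyl 3,3-dimethoxypropanoate
Product: 7 methyl diformylacetate, via formyl acetal sodium enolate 6 (not isolated)
Conditions: NaH, HCO2Me, Et2O, 0 °C → rt; then 2 M aq. HCl, rt
Reagents that add atoms: methyl formate COC=O; water O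
Why: Crossed Claisen formylation of the ester enolate by methyl formate is pulled forward by formation of the stabilised sodium enolate, and aqueous acid then hydrolyses the dimethyl acetal to the second formyl group, leaving the strongly enolised, hydrogen-bonded tricarbonyl compound.

Step 4
Reactants: 4 (6R)-6-methyl-3,6-dihydro-2H-pyran-2-one; 7 methyl diformylacetate
Product: 9 methyl (2Z)-2-[(2R,3S,4S)-3-formyl-2-methyl-6-oxooxan-4-yl]-3-hydroxyprop-2-enoate, via cis-fused cyclobutanol 8 (not isolated)
Conditions: hν (450 W medium-pressure Hg lamp, Corex filter), degassed MeCN, 0–5 °C, 4 in excess (3 equiv, recovered); then rt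
Reagents that add atoms: none
Why: The hydrogen-bonded enol of 7 is excited as an enone and adds stepwise through a 1,4-diradical to the cis alkene of 4; the resulting β-hydroxy aldehyde cyclobutane 8 then relieves its strain by retro-aldol cleavage of the bond between the carbinol carbon and the quaternary carbon, so that the former becomes the formyl group on C3 and the latter the enolised formylacetate on C4 (de Mayo reaction). The closest known reaction type is the de Mayo reaction of methyl diformylacetate with cyclopentenes that carry an allylic methyl group. The only ring closed is the cyclobutane, by radical recombination of the 1,4-diradical in a formal [2+2] sense, and it is opened again in the same operation, so no new ring remains. The new stereocentre C4 (S) is set by approach of the enol to the face of the nearly flat lactone opposite the C2 methyl group; C3 arises cis to it (cis ring fusion) but is reset in step 5. The step needs the orientation in which the hydroxymethine carbon bonds to C3 and the fully substituted carbon to C4, and this is secured sterically: the bulky carbon carrying ester and formyl groups should go to the alkene carbon flanked by CH2, the small carbon to the one flanked by the branched CH(CH3)O carbon. The face-epimeric adduct is a diastereomer at this stage and has to be removed here by chromatography, because after step 5 it would end as the enantiomer.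

Step 5
Reactants: 9 methyl (2Z)-2-[(2R,3S,4S)-3-formyl-2-methyl-6-oxooxan-4-yl]-3-hydroxyprop-2-enoate
Product: 11 elenolic acid, via ethylidene enal acid 10 (not isolated)
Conditions: Et3N (2.5 equiv), CH2Cl2, 0 °C → rt; then AcOH (3 equiv), rt, until closure and equilibration are complete; aq. citric acid work-up
Reagents that add atoms: none
Why: E1cB elimination of the β-acyloxy aldehyde expels the C2 carboxylate and opens the lactone to the ethylidene enal 10, whose enol oxygen then adds to C2 in a 6-endo oxa-Michael closure; since C2 (retro-oxa-Michael) and C3 (enolisation) can both equilibrate, the fixed C4 centre should dictate the outcome, with the arm pseudoaxial to avoid A(1,2) strain with the C5 ester, the formyl group trans to it and the methyl group equatorial and hence cis to formyl, which is the (2S,3S,4S) array.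

Step 6
Reactants: 12 hydroxytyrosol
Product: 13 2-[3,4-bis(benzyloxy)phenyl]ethan-1-ol
Conditions: BnBr (2.2 equiv), K2CO3, acetone, reflux, under Ar
Reagents that add atoms: benzyl bromide BrCc1ccccc1
Why: Williamson etherification in which K2CO3 deprotonates only the two phenols, so that the primary alcohol stays free.

Step 7
Reactants: 11 elenolic acid; 13 2-[3,4-bis(benzyloxy)phenyl]ethan-1-ol
Product: 14 methyl (2S,3S,4S)-4-{2-[2-(3,4-bis(benzyloxy)phenyl)ethoxy]-2-oxoethyl}-3-formyl-2-methyl-3,4-dihydro-2H-pyran-5-carboxylate
Conditions: DCC, DMAP (10 mol %), CH2Cl2, 0 °C → rt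
Reagents that add atoms: none
Why: Steglich esterification of an unhindered primary alcohol; C4 carries no acidifying group, and C2 and C3 already sit in their equilibrium configuration, so transient base catalysis should not move them.

Step 8
Reactants: 14 methyl (2S,3S,4S)-4-{2-[2-(3,4-bis(benzyloxy)phenyl)ethoxy]-2-oxoethyl}-3-formyl-2-methyl-3,4-dihydro-2H-pyran-5-carboxylate
Product: 15 methyl (2S,3S,4S)-4-{2-[2-(3,4-dihydroxyphenyl)ethoxy]-2-oxoethyl}-3-formyl-2-methyl-3,4-dihydro-2H-pyran-5-carboxylate
Conditions: H2 (1 atm), 10% Pd/C, EtOAc, rt
Reagents that add atoms: none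
Why: Hydrogenolysis of the two aryl benzyl ethers under neutral conditions; an aliphatic aldehyde and the push–pull enol ether double bond are reduced far more slowly on palladium than a benzylic C–O bond is cleaved, and no stereocentre is involved.

**Compound list**

1 | (R)-but-3-en-2-ol | C[C@@H](O)C=C | starting material
2 | but-3-enoic acid | C=CCC(=O)O | starting material
3 | (2R)-but-3-en-2-yl but-3-enoate | C[C@@H](OC(=O)CC=C)C=C | intermediate
4 | (6R)-6-methyl-3,6-dihydro-2H-pyran-2-one | C[C@@H]1C=CCC(=O)O1 | intermediate
5 | methyl 3,3-dimethoxypropanoate | COC(CC(=O)OC)OC | starting material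
6 | methyl 2-formyl-3,3-dimethoxypropanoate (present as its sodium enolate) | COC(=O)C(C=O)C(OC)OC | intermediate
7 | methyl diformylacetate (methyl 2-formyl-3-oxopropanoate, enolised) | COC(=O)C(C=O)C=O | intermediate
8 | methyl (1R,2R,6S)-7-formyl-8-hydroxy-2-methyl-4-oxo-3-oxabicyclo[4.2.0]octane-7-carboxylate (cis-fused, cyclobutane anti to the methyl group, epimers at C7 and C8) | C[C@H]1OC(=O)C[C@H]2[C@@H]1C(O)C2(C=O)C(=O)OC | intermediate
9 | methyl (2Z)-2-[(2R,3S,4S)-3-formyl-2-methyl-6-oxooxan-4-yl]-3-hydroxyprop-2-enoate | C[C@H]1OC(=O)C[C@H](/C(C(=O)OC)=C/O)[C@@H]1C=O | intermediate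
10 | (3S,4E)-4-formyl-3-[(1Z)-1-hydroxy-3-methoxy-3-oxoprop-1-en-2-yl]hex-4-enoic acid | OC(=O)C[C@H](/C(C(=O)OC)=C/O)/C(C=O)=C\C | intermediate
11 | elenolic acid, 2-[(2S,3S,4S)-3-formyl-5-(methoxycarbonyl)-2-methyl-3,4-dihydro-2H-pyran-4-yl]acetic acid | COC(=O)C1=CO[C@@H](C)[C@@H](C=O)[C@@H]1CC(=O)O | intermediate
12 | hydroxytyrosol, 4-(2-hydroxyethyl)benzene-1,2-diol | OCCc1ccc(O)c(O)c1 | starting material
13 | 2-[3,4-bis(benzyloxy)phenyl]ethan-1-ol | OCCc1ccc(OCc2ccccc2)c(OCc2ccccc2)c1 | intermediate
14 | methyl (2S,3S,4S)-4-{2-[2-(3,4-bis(benzyloxy)phenyl)ethoxy]-2-oxoethyl}-3-formyl-2-methyl-3,4-dihydro-2H-pyran-5-carboxylate | COC(=O)C1=CO[C@@H](C)[C@@H](C=O)[C@@H]1CC(=O)OCCc1ccc(OCc2ccccc2)c(OCc2ccccc2)c1 | intermediate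
15 | methyl (2S,3S,4S)-4-{2-[2-(3,4-dihydroxyphenyl)ethoxy]-2-oxoethyl}-3-formyl-2-methyl-3,4-dihydro-2H-pyran-5-carboxylate | COC(=O)C1=CO[C@@H](C)[C@@H](C=O)[C@@H]1CC(=O)OCCc1ccc(O)c(O)c1 | target

**Step count and risks**

Total step count: 8. Longest linear sequence: 6 steps (steps 1, 2, 4, 5, 7, 8).

The three steps most likely to fail:

**Step 4.** The photoaddition may take the wrong orientation (quaternary carbon bonding to C3), a single methyl group may discriminate the two faces only weakly, and the adduct may undergo secondary photolysis. The fallback sets out from 7 and comes back at 9. Compound 7 is irradiated under the same conditions with (1R,2R)-2-methylcyclopent-3-en-1-ol F1, a five-membered alkene with an allylic methyl group for which this orientation and the attack anti to methyl are the established ones. The photoproduct should be the cis-fused lactol methyl (4aS,6R,7R,7aS)-1,6-dihydroxy-7-methyl-1,4a,5,6,7,7a-hexahydrocyclopenta[c]pyran-4-carboxylate F2. MeOH with PPTS converts it into the methyl acetal of that lactol F3, and Dess–Martin periodinane oxidises the secondary alcohol to the cyclopentanone methyl acetal F4. Baeyer–Villiger oxidation (mCPBA, NaHCO3, CH2Cl2), in which the more substituted methyl-bearing carbon migrates with retention, then gives the δ-lactone methyl acetal F5. Aqueous acid (1 M HCl, THF) hydrolyses the acetal to 9.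

**Step 5.** Stereoconvergence at C2 may be incomplete during the ring closure, with the epimer having methyl trans to formyl persisting, and the open enal may oligomerise under base. The fallback sets out from 9 and comes back at 11; it avoids the elimination and moves the C2 oxygen stereospecifically. The formyl group is masked by converting 9, through its hemiacetal tautomer, into the δ-lactone methyl acetal F5 (MeOH, PPTS). LiOH (THF–H2O, 0 °C) opens the lactone to the (1R)-hydroxy acid acetal F6, which is used at once. Mitsunobu lactonisation (PPh3, DIAD, toluene) closes it again with inversion of the carbinol carbon, giving the C2-epimeric δ-lactone methyl acetal F7. A second saponification gives the (1S)-hydroxy acid acetal F8. Aqueous acid (1 M HCl, THF) then hydrolyses the acetal, and the C2 hydroxyl condenses with the liberated C6 formyl (enol) carbon with loss of water to the vinylogous carbonate. This gives 11 with C2 fixed by the inversion and C3 and C4 carried over from step 4.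

**Step 8.** The formyl group or the enol ether double bond may be over-reduced while the benzyl ethers are being cleaved, or the debenzylation may stall on a poisoned catalyst. The fallback sets out from 12 and 11 and comes back at 15. Compound 12 is protected as the catechol acetonide 2-(2,2-dimethyl-1,3-benzodioxol-5-yl)ethan-1-ol F9 (2,2-dimethoxypropane, CSA cat., CHCl3, reflux). It is coupled with 11 under the conditions of step 7 to the acetonide ester F10. The catechol is released with TFA–H2O (9:1, 0 °C → rt), conditions that use no reducing agent and under which the formyl group, the enol ether and both esters are expected to persist.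

Further compounds

F1 | step 4 | (1R,2R)-2-methylcyclopent-3-en-1-ol | C[C@H]1[C@H](O)CC=C1
F2 | step 4 | methyl (4aS,6R,7R,7aS)-1,6-dihydroxy-7-methyl-1,4a,5,6,7,7a-hexahydrocyclopenta[c]pyran-4-carboxylate (lactol epimers at C1) | C[C@H]1[C@H](O)C[C@@H]2C(C(=O)OC)=COC(O)[C@H]12
F3 | step 4 | methyl (4aS,6R,7R,7aS)-6-hydroxy-1-methoxy-7-methyl-1,4a,5,6,7,7a-hexahydrocyclopenta[c]pyran-4-carboxylate (anomers at C1) | C[C@H]1[C@H](O)C[C@@H]2C(C(=O)OC)=COC(OC)[C@H]12
F4 | step 4 | methyl (4aS,7R,7aS)-1-methoxy-7-methyl-6-oxo-1,4a,5,6,7,7a-hexahydrocyclopenta[c]pyran-4-carboxylate (anomers at C1) | C[C@H]1C(=O)C[C@@H]2C(C(=O)OC)=COC(OC)[C@H]12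
F5 | step 4 | δ-lactone methyl acetal, the cyclic methyl acetal of the hemiacetal tautomer of 9 (2-methoxydihydropyran cis-fused to the lactone, lactone methyl centre R, anomers at the acetal carbon) | C[C@H]1OC(=O)C[C@@H]2C(C(=O)OC)=COC(OC)[C@H]12
F6 | step 5 | 2-[(3S,4S)-3-[(1R)-1-hydroxyethyl]-2-methoxy-5-(methoxycarbonyl)-3,4-dihydro-2H-pyran-4-yl]acetic acid (anomers at C2 of the pyran) | C[C@@H](O)[C@H]1C(OC)OC=C(C(=O)OC)[C@H]1CC(=O)O
F7 | step 5 | C2-epimeric δ-lactone methyl acetal (as F5 but lactone methyl centre S) | C[C@@H]1OC(=O)C[C@@H]2C(C(=O)OC)=COC(OC)[C@H]12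
F8 | step 5 | 2-[(3S,4S)-3-[(1S)-1-hydroxyethyl]-2-methoxy-5-(methoxycarbonyl)-3,4-dihydro-2H-pyran-4-yl]acetic acid (anomers at C2 of the pyran) | C[C@H](O)[C@H]1C(OC)OC=C(C(=O)OC)[C@H]1CC(=O)O
F9 | step 8 | 2-(2,2-dimethyl-1,3-benzodioxol-5-yl)ethan-1-ol | OCCc1ccc2OC(C)(C)Oc2c1
F10 | step 8 | methyl (2S,3S,4S)-4-{2-[2-(2,2-dimethyl-1,3-benzodioxol-5-yl)ethoxy]-2-oxoethyl}-3-formyl-2-methyl-3,4-dihydro-2H-pyran-5-carboxylate | COC(=O)C1=CO[C@@H](C)[C@@H](C=O)[C@@H]1CC(=O)OCCc1ccc2OC(C)(C)Oc2c1
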